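A direct plan would turn the aryl methyl ketone A1 by a carboxyethyl-ylide Wittig reaction into the E-alkenoic acid A2, hydrogenate it asymmetrically to the (S)-acid A3, join two molecules by borylation/Suzuki coupling (diacid A4), extend both chains by decarboxylative alkenylation of the bis(N-acyloxyphthalimide) A5, and demethylate the dimethyl ether A6 last.
Its weakest steps would be:
- the Wittig olefination, because the alkene geometry would fix the enantiopurity of everything after it;
- the twofold radical chain extension, because two couplings on one molecule are each open to hydrogen abstraction;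
- the twofold ether cleavage, because it would put hot thiolate on an oxidation-prone biphenol at the very end.

The route rests on cutting the C4–C4' biaryl bond (phenol numbering) last and forming it from two C–H bonds. Two molecules of unprotected (S)-curcuphenol are united para to their hydroxyl groups by anodic dehydrogenative coupling, a union of two like-polarised carbons that the 2-alkyl-5-methylphenol rings invite, since C4 is their only open and unhindered spin-bearing carbon. In one operation this gives the whole C2-symmetric target with no halide, boron or protecting group. The monomer's benzene ring is built on the carboxyl end of (S)-citronellic acid, which supplies side chain, stereocentre and alkene ready-made. Hence no alkene geometry must be controlled, no chain is extended on the dimer and no ether is cleaved.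

Key step: step 5

Assumption: (S)-citronellic acid is commercially available in high enantiomeric purity; the ring stereocentres of 6–10 form as mixtures, which converge because all become sp2 carbons by step 4.

Step 1
Reactants: 1 (S)-citronellic acid [(3S)-3,7-dimethyloct-6-enoic acid]; 2 potassium ethyl malonate
Product: 4 ethyl (5S)-5,9-dimethyl-3-oxodec-8-enoate, via citronelloyl imidazolide 3 (not isolated)
Conditions: CDI (1.1 equiv), THF, rt; then added to 2 (1.5 equiv), MgCl2 (1.5 equiv), Et3N (1.5 equiv), MeCN, rt → 40 °C; 1 M HCl
Reagents that add atoms: potassium ethyl malonate (2), CCOC(=O)CC(=O)[O-].[K+]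
Why: Masamune–Brooks homologation, in which the acyl imidazolide 3 C-acylates the magnesium enolate of the malonate half-ester and the adduct loses CO2 to give the β-keto ester, under conditions free of strong acid or Lewis acid that leave the alkene alone and cannot invert the stereocentre, which sits β to the carbonyl carbon and carries no acidic hydrogen.

Step 2
Reactants: 4 ethyl (5S)-5,9-dimethyl-3-oxodec-8-enoate; 5 (E)-but-2-enal (crotonaldehyde)
Product: 7 ethyl 4-hydroxy-6-methyl-3-[(2S)-6-methylhept-5-en-2-yl]-2-oxocyclohexane-1-carboxylate (mixture of ring diastereomers), via acyclic Michael adduct 6 (not isolated)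
Conditions: NaOEt (0.1 equiv), EtOH, −10 °C, 5 (1.1 equiv) added slowly, then rt; AcOH (0.1 equiv)
Reagents that add atoms: (E)-but-2-enal (5), C/C=C/C=O
Why: Robinson-type annulation by Michael addition and intramolecular aldol addition, in which the doubly activated C2 carbanion of 4 adds to the β-carbon of the enal (placing the future ring methyl group) and the other α-carbon of the ketone, C4, then closes onto the aldehyde, the only enolate–carbonyl pairing in 6 that gives a six-membered ring, while the new ring stereocentres need no control and the side-chain centre is not enolisable.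

Step 3
Reactants: 7 ethyl 4-hydroxy-6-methyl-3-[(2S)-6-methylhept-5-en-2-yl]-2-oxocyclohexane-1-carboxylate
Product: 9 5-methyl-2-[(2S)-6-methylhept-5-en-2-yl]cyclohex-2-en-1-one (both C5 epimers), via enone carboxylic acid 8 (not isolated)
Conditions: KOH (3 equiv), EtOH/H2O, rt → 50 °C; then 1 M HCl to pH 3–4, 45 °C
Reagents that add atoms: none
Why: Ester saponification and E1cB dehydration of the β-hydroxy ketone in base, followed by decarboxylation of the β-keto acid 8 through its cyclic six-membered transition state on mild acidification, a sequence in which the side-chain stereocentre sits on the α-substituent of the enone where its hydrogen is cross-conjugated and not acidic, and in which brief contact with dilute acid should spare the trisubstituted alkene.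

Step 4
Reactants: 9 5-methyl-2-[(2S)-6-methylhept-5-en-2-yl]cyclohex-2-en-1-one
Product: 12 (S)-curcuphenol [5-methyl-2-[(2S)-6-methylhept-5-en-2-yl]phenol], via silyl dienol ether 10 (not isolated), via cyclohexa-2,5-dienone 11 (not isolated)
Conditions: LiN(iPr)2 (LDA, 1.1 equiv), THF, −78 °C; Me3SiCl (1.2 equiv), −78 → 0 °C; then Pd(OAc)2 (1.05 equiv), MeCN, rt
Reagents that add atoms: none
Why: Saegusa–Ito dehydrogenation, in which kinetic deprotonation at C6 and O-silylation give the cross-conjugated silyl dienol ether 10, transfer of the enolate to Pd(OAc)2 gives a divalent palladium enolate, and β-hydride elimination of H5 gives the dienone 11, whose C4 methylene group allows immediate tautomerisation to the phenol, while the side-chain centre has no acidic hydrogen and the isolated trisubstituted alkene should not engage palladium diacetate at room temperature.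

Step 5
Reactants: 12 (S)-curcuphenol (two molecules)
Product: 13 2,2'-dimethyl-5,5'-bis[(2S)-6-methylhept-5-en-2-yl]-1,1'-biphenyl-4,4'-diol (CNP0163343.1)
Conditions: undivided cell, boron-doped diamond anode, nickel cathode, 1,1,1,3,3,3-hexafluoropropan-2-ol (HFIP), methyltributylammonium methyl sulfate (0.1 M), 12 (0.2 M), 5 mA cm−2, about 1 F per mol of 12, 25 °C, argon; aq. Na2S2O4 wash
Reagents that add atoms: none
Why: Anodic one-electron oxidation of 12, whose OH group is hydrogen-bonded to HFIP, and loss of a proton give a phenoxyl radical with spin density at C4 and C6; C4 bonds to C4 of a second molecule of 12 (or of a second radical), loss of a further electron and of two protons re-aromatises both rings to the 4,4'-biphenol, and the cathode reduces the protons to H2. This is the known anodic dehydrogenative para,para'-homocoupling of 2,5-dialkylphenols of the thymol type at boron-doped diamond in HFIP, a union of two carbons of like polarity, applied here to a phenol that carries an alkenyl side chain. No ring is closed. No stereocentre is made: the biaryl axis has only one ortho methyl group per ring and rotates freely, and the two benzylic centres come unchanged from 12, so that S monomer can only give the S,S dimer, while any R monomer would end up mainly in the separable meso dimer. The step needs coupling at C4 in preference to C6 or oxygen, and oxidation of the phenol in preference to the alkenes and the product: C4 is the open para carbon whereas C6 is wedged between OH and CH3 and C2 is substituted, HFIP shields the oxygen, the phenol is oxidised at a far lower potential than a trisubstituted alkene that the phenoxyl oxygen could reach only through a seven- or eight-membered ring, and the two ortho methyl groups twist the product out of the planarity that a diphenoquinone requires. Low current density and a charge near the theoretical 1 F per mol should hold back the second electron transfer, which would lead to an ortho-quinone methide and loss of the stereocentre.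

Compound list
1 | (S)-citronellic acid, (3S)-3,7-dimethyloct-6-enoic acid | CC(C)=CCC[C@H](C)CC(=O)O | starting material
2 | potassium ethyl malonate (potassium 3-ethoxy-3-oxopropanoate) | CCOC(=O)CC(=O)[O-].[K+] | starting material
3 | 1-[(3S)-3,7-dimethyloct-6-enoyl]-1H-imidazole (citronelloyl imidazolide, not isolated) | CC(C)=CCC[C@H](C)CC(=O)n1ccnc1 | intermediate
4 | ethyl (5S)-5,9-dimethyl-3-oxodec-8-enoate | CC(C)=CCC[C@H](C)CC(=O)CC(=O)OCC | intermediate
5 | (E)-but-2-enal (crotonaldehyde) | C/C=C/C=O | starting material
6 | ethyl (5S)-5,9-dimethyl-3-oxo-2-(4-oxobutan-2-yl)dec-8-enoate (Michael adduct, not isolated) | CC(C)=CCC[C@H](C)CC(=O)C(C(=O)OCC)C(C)CC=O | intermediate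
7 | ethyl 4-hydroxy-6-methyl-3-[(2S)-6-methylhept-5-en-2-yl]-2-oxocyclohexane-1-carboxylate (ring diastereomers) | CC(C)=CCC[C@H](C)C1C(O)CC(C)C(C(=O)OCC)C1=O | intermediate
8 | 6-methyl-3-[(2S)-6-methylhept-5-en-2-yl]-2-oxocyclohex-3-ene-1-carboxylic acid (formed as its potassium salt, not isolated) | CC(C)=CCC[C@H](C)C1=CCC(C)C(C(=O)O)C1=O | intermediate
9 | 5-methyl-2-[(2S)-6-methylhept-5-en-2-yl]cyclohex-2-en-1-one (C5 epimers) | CC(C)=CCC[C@H](C)C1=CCC(C)CC1=O | intermediate
10 | trimethyl({3-methyl-6-[(2S)-6-methylhept-5-en-2-yl]cyclohexa-1,5-dien-1-yl}oxy)silane (not isolated) | CC(C)=CCC[C@H](C)C1=CCC(C)C=C1O[Si](C)(C)C | intermediate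
11 | 5-methyl-2-[(2S)-6-methylhept-5-en-2-yl]cyclohexa-2,5-dien-1-one (not isolated) | CC(C)=CCC[C@H](C)C1=CCC(C)=CC1=O | intermediate
12 | (S)-curcuphenol, 5-methyl-2-[(2S)-6-methylhept-5-en-2-yl]phenol | CC(C)=CCC[C@H](C)c1ccc(C)cc1O | intermediate
13 | 2,2'-dimethyl-5,5'-bis[(2S)-6-methylhept-5-en-2-yl]-1,1'-biphenyl-4,4'-diol (CNP0163343.1) | CC(C)=CCC[C@H](C)c1cc(-c2cc([C@@H](C)CCC=C(C)C)c(O)cc2C)c(C)cc1O | target

Total step count: 5. Longest linear sequence: 5 steps (1 → 4 → 7 → 9 → 12 → 13); two molecules of 12 meet in the last step.

Steps most likely to fail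

Step 5. The radical coupling may leak to C6 or to oxygen. The biphenol, or a monomer on its way to an ortho-quinone methide, may be oxidised further, and the alkenes may suffer anodic or acid-induced attack in HFIP. The fallback sets out from 12. Para-iodination with N-iodosuccinimide (MeCN, 0 °C) would give 4-iodo-5-methyl-2-[(2S)-6-methylhept-5-en-2-yl]phenol F1. Pd(dppf)Cl2 (5 mol %), bis(pinacolato)diboron (0.55 equiv) and K2CO3 in DMSO at 80 °C would then convert about half of F1 into 5-methyl-2-[(2S)-6-methylhept-5-en-2-yl]-4-(4,4,5,5-tetramethyl-1,3,2-dioxaborolan-2-yl)phenol F2. Suzuki–Miyaura coupling of F2 with the remaining F1 in the same flask, on the free phenoxides, would come back to the route at 13.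

Step 4. Enolisation may go toward C4 instead of C6, β-hydride elimination may stay incomplete, or divalent palladium may engage the side-chain alkene. The fallback sets out from 9. The lithium enolate (LiN(iPr)2, THF, −78 °C) would be trapped with PhSeBr to give 5-methyl-2-[(2S)-6-methylhept-5-en-2-yl]-6-(phenylselanyl)cyclohex-2-en-1-one F3, with selenium expected trans to the C5 methyl group and hence syn to H5. NaIO4 in aqueous THF (0 °C → rt) would oxidise F3 to the selenoxide 5-methyl-2-[(2S)-6-methylhept-5-en-2-yl]-6-(phenylseleninyl)cyclohex-2-en-1-one F4. Its syn-elimination would give the dienone 11, which tautomerises, and the fallback comes back to the route at 12.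

Step 2. 1,2-Addition to the aldehyde (Knoevenagel condensation and 2H-pyran formation) may compete with Michael addition, crotonaldehyde may oligomerise under base, and a second Michael addition may occur. The fallback sets out from 4 and replaces the aldehyde acceptor by an ester.
- NaOEt (1.1 equiv) and ethyl (E)-crotonate in refluxing EtOH would effect Michael addition and Claisen (Dieckmann-type) ring closure to ethyl 6-methyl-3-[(2S)-6-methylhept-5-en-2-yl]-2,4-dioxocyclohexane-1-carboxylate F5.
- Aqueous KOH and then dilute HCl would hydrolyse and decarboxylate F5 to 5-methyl-2-[(2S)-6-methylhept-5-en-2-yl]cyclohexane-1,3-dione F6.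
- Me2SO4 and K2CO3 in acetone would give the enol ether 3-methoxy-5-methyl-2-[(2S)-6-methylhept-5-en-2-yl]cyclohex-2-en-1-one F7.
- iBu2AlH (toluene, −78 °C) would reduce F7 to 3-methoxy-5-methyl-2-[(2S)-6-methylhept-5-en-2-yl]cyclohex-2-en-1-ol F8, and 1 M HCl at 0 °C would hydrolyse and transpose F8 (Stork–Danheiser sequence), coming back to the route at 9.

Further compounds
F1 | step 5 | 4-iodo-5-methyl-2-[(2S)-6-methylhept-5-en-2-yl]phenol | CC(C)=CCC[C@H](C)c1cc(I)c(C)cc1O
F2 | step 5 | 5-methyl-2-[(2S)-6-methylhept-5-en-2-yl]-4-(4,4,5,5-tetramethyl-1,3,2-dioxaborolan-2-yl)phenol | CC(C)=CCC[C@H](C)c1cc(B2OC(C)(C)C(C)(C)O2)c(C)cc1O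
F3 | step 4 | 5-methyl-2-[(2S)-6-methylhept-5-en-2-yl]-6-(phenylselanyl)cyclohex-2-en-1-one | CC(C)=CCC[C@H](C)C1=CCC(C)C([Se]c2ccccc2)C1=O
F4 | step 4 | 5-methyl-2-[(2S)-6-methylhept-5-en-2-yl]-6-(phenylseleninyl)cyclohex-2-en-1-one | CC(C)=CCC[C@H](C)C1=CCC(C)C([Se](=O)c2ccccc2)C1=O
F5 | step 2 | ethyl 6-methyl-3-[(2S)-6-methylhept-5-en-2-yl]-2,4-dioxocyclohexane-1-carboxylate | CC(C)=CCC[C@H](C)C1C(=O)CC(C)C(C(=O)OCC)C1=O
F6 | step 2 | 5-methyl-2-[(2S)-6-methylhept-5-en-2-yl]cyclohexane-1,3-dione | CC(C)=CCC[C@H](C)C1C(=O)CC(C)CC1=O
F7 | step 2 | 3-methoxy-5-methyl-2-[(2S)-6-methylhept-5-en-2-yl]cyclohex-2-en-1-one | CC(C)=CCC[C@H](C)C1=C(OC)CC(C)CC1=O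
F8 | step 2 | 3-methoxy-5-methyl-2-[(2S)-6-methylhept-5-en-2-yl]cyclohex-2-en-1-ol | CC(C)=CCC[C@H](C)C1=C(OC)CC(C)CC1O
A1 | direct plan | 1-(5-bromo-2-methoxy-4-methylphenyl)ethan-1-one | CC(=O)c1cc(Br)c(C)cc1OC
A2 | direct plan | (E)-4-(5-bromo-2-methoxy-4-methylphenyl)pent-3-enoic acid | C/C(=C\CC(=O)O)c1cc(Br)c(C)cc1OC
A3 | direct plan | (S)-4-(5-bromo-2-methoxy-4-methylphenyl)pentanoic acid | OC(=O)CC[C@H](C)c1cc(Br)c(C)cc1OC
A4 | direct plan | (4S,4'S)-4,4'-(4,4'-dimethoxy-6,6'-dimethylbiphenyl-3,3'-diyl)dipentanoic acid | OC(=O)CC[C@H](C)c1cc(-c2cc([C@@H](C)CCC(=O)O)c(OC)cc2C)c(C)cc1OC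
A5 | direct plan | bis(1,3-dioxoisoindolin-2-yl) (4S,4'S)-4,4'-(4,4'-dimethoxy-6,6'-dimethylbiphenyl-3,3'-diyl)dipentanoate | O=C(ON1C(=O)c2ccccc2C1=O)CC[C@H](C)c1cc(-c2cc([C@@H](C)CCC(=O)ON3C(=O)c4ccccc4C3=O)c(OC)cc2C)c(C)cc1OC
A6 | direct plan | 4,4'-dimethoxy-2,2'-dimethyl-5,5'-bis[(2S)-6-methylhept-5-en-2-yl]-1,1'-biphenyl | CC(C)=CCC[C@H](C)c1cc(-c2cc([C@@H](C)CCC=C(C)C)c(OC)cc2C)c(C)cc1OC
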